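In ring A, the ring oxygen O1 (on C8a) and the methoxy oxygen on C6 are para to each other, and the other two oxygens sit on C5 and C8. Ring A is therefore the reduced, O-methylated form of a 2,5-dialkoxy-1,4-benzoquinone whose carbonyls are C5 and C8.
The C5 and C8 O-methyl groups are traced back (reduction, methylation) to the 6-methoxyflavone-5,8-quinone. The strategic cut is its C6–O bond, which is traced back to methanol and the unsubstituted flavone-5,8-quinone by oxidative conjugate addition.
That quinone comes from the 5-hydroxyflavone by para-hydroxylation at C8 and a neutral dehydrogenation that spares the B-ring hydroquinone dimethyl ether.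
Rings A and B are bought. The pyranone ring C is the only ring made (C-aroylation of 2,6-dihydroxyacetophenone, then O1–C2 cyclodehydration). Everything afterwards is stepwise oxygenation of ring A, first at C8 and then at C6.

Key step: step 5

Remark: the target has no stereocentre and the C2–C1' bond rotates freely, so it is achiral and needs no stereocontrol. The only selectivity issue is C6 versus C7.

Step 1
Reactants: 1 2,6-dihydroxyacetophenone; 2 2,5-dimethoxybenzoyl chloride
Product: 3 1-(2,6-dihydroxyphenyl)-3-(2,5-dimethoxyphenyl)propane-1,3-dione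
Conditions: LiHMDS (4.2 equiv), THF, −78 to −10 °C; then 2 (1.0 equiv), −78 °C to rt; aq. HCl
Reagents that add atoms: none
Why: Claisen-type C-aroylation of a lithium polyanion: with both phenols and the methyl ketone deprotonated, the enolate carbon is by far the most nucleophilic site, so one equivalent of 2 should give the β-diketone directly (the outcome of a Baker–Venkataraman sequence without the ester stage), the fourth equivalent of base storing the product as its enolate.

Step 2
Reactants: 3 1-(2,6-dihydroxyphenyl)-3-(2,5-dimethoxyphenyl)propane-1,3-dione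
Product: 4 5-hydroxy-2-(2,5-dimethoxyphenyl)-4H-chromen-4-one
Conditions: H2SO4 (cat.), AcOH, 95 °C
Reagents that add atoms: none
Why: Acid-catalysed cyclodehydration of an o-hydroxyaryl β-diketone (closing stage of the Baker–Venkataraman flavone synthesis, 6-exo attack of a phenol oxygen on the aroyl carbonyl and loss of water); the two phenols of 3 are equivalent, so a single flavone should result and the spare OH ends as the chelated 5-OH.

Step 3
Reactants: 4 5-hydroxy-2-(2,5-dimethoxyphenyl)-4H-chromen-4-one
Product: 6 5,8-dihydroxy-2-(2,5-dimethoxyphenyl)-4H-chromen-4-one, via C8 aryl sulfate 5 (not isolated)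
Conditions: K2S2O8, aq. KOH, pyridine, 10–20 °C; acidify to pH 5 and remove unchanged 4; then aq. HCl, 90 °C, N2
Reagents that add atoms: potassium persulfate, [K+].[K+].[O-]S(=O)(=O)OOS(=O)(=O)[O-]
Why: Elbs persulfate oxidation: the phenolate of 4 attacks the peroxide O–O bond through its para carbon C8 to give aryl sulfate 5, which aqueous acid hydrolyses to the quinol; this ionic para-hydroxylation is the established way from 5-hydroxyflavones to 5,8-dihydroxyflavones and is preferred to Fremy's salt, whose hydrogen abstraction is hampered by the O5–H···O4 chelate.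

Step 4
Reactants: 6 5,8-dihydroxy-2-(2,5-dimethoxyphenyl)-4H-chromen-4-one
Product: 7 2-(2,5-dimethoxyphenyl)chromene-4,5,8-trione
Conditions: activated MnO2, MgSO4, CH2Cl2, rt, dark; filter through Celite and use at once
Reagents that add atoms: none
Why: Heterogeneous two-electron dehydrogenation of an acylhydroquinone with MnO2 under neutral, anhydrous conditions, mild enough to leave the B-ring 1,4-dimethoxyarene untouched (CAN or AgO/HNO3 would not) and to deliver the electrophilic quinone by simple filtration.

Step 5
Reactants: 7 2-(2,5-dimethoxyphenyl)chromene-4,5,8-trione; 8 methanol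
Product: 10 6-methoxy-2-(2,5-dimethoxyphenyl)chromene-4,5,8-trione, via 6-methoxy-5,8-hydroquinone adduct 9 (not isolated)
Conditions: ZnCl2 (anhydrous, 1 equiv), activated MnO2 (5 equiv), MeOH–CH2Cl2 1:1, rt, dark
Reagents that add atoms: methanol (8), CO
Why: Zinc-activated methanol adds in 1,4 fashion to the enone C8(=O)–C7=C6 at C6, the adduct tautomerises to hydroquinone 9, and MnO2 (directly, or by regenerating 7 after 7 has oxidised 9) dehydrogenates 9 to 10, so one C6–O bond forms, no ring closes and no stereocentre arises. The closest known reaction type is the ZnCl2-promoted oxidative addition of methanol to 1,4-benzoquinone and methoxy-1,4-benzoquinone, which stops at the 2,5-dimethoxyquinone, and in situ MnO2 oxidation of acylhydroquinones in the presence of a nucleophile is likewise established. The step needs C6 over C7 selectivity: O1 donates through C8a=C4a into C5=O, which therefore behaves as a vinylogous ester, so C8=O is the better acceptor and its β-carbon is C6, and attack there leaves the O1–C8a=C4a–C5=O push–pull unit intact in the transition state. Because C4=O competes for the same donation and forms a bidentate pocket with C5=O, the bias is smaller than in methoxybenzoquinone; methanol as co-solvent keeps zinc solvated and weakly bound, and strongly chelating Lewis acids (Mg, Ti, Sn, B) are excluded because a C4=O/C5=O chelate would activate C5=O and send methanol to C7. Attack at C8a or C2 is reversible and cannot aromatise, so it drains back, whereas 10 carries a donor oxygen on each quinone C=C and should resist a second addition.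

Step 6
Reactants: 10 6-methoxy-2-(2,5-dimethoxyphenyl)chromene-4,5,8-trione
Product: 9 5,8-dihydroxy-6-methoxy-2-(2,5-dimethoxyphenyl)-4H-chromen-4-one
Conditions: Na2S2O4, EtOAc–H2O, rt, Ar; organic layer dried and concentrated under Ar
Reagents that add atoms: none
Why: Standard dithionite reduction of a p-quinone to its hydroquinone in a two-phase system, which returns 9 free of any oxidant after purification and structural assignment at the stable quinone stage; the pyranone and the aryl ethers are inert.

Step 7
Reactants: 9 5,8-dihydroxy-6-methoxy-2-(2,5-dimethoxyphenyl)-4H-chromen-4-one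
Product: 11 5,6,8-trimethoxy-2-(2,5-dimethoxyphenyl)-4H-chromen-4-one
Conditions: Me2SO4 (5 equiv), K2CO3 (anhydrous, 8 equiv), acetone, reflux, Ar
Reagents that add atoms: dimethyl sulfate, COS(=O)(=O)OC
Why: Williamson-type exhaustive O-methylation: the free 8-OH reacts quickly and the chelated 5-OH follows on prolonged reflux with excess dimethyl sulfate and carbonate, as is usual for 5-hydroxyflavones, while inert gas prevents re-oxidation of the phenolates.

Compound list
1 | 2,6-dihydroxyacetophenone | CC(=O)c1c(O)cccc1O | starting material
2 | 2,5-dimethoxybenzoyl chloride | COc1ccc(OC)c(C(=O)Cl)c1 | starting material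
3 | 1-(2,6-dihydroxyphenyl)-3-(2,5-dimethoxyphenyl)propane-1,3-dione | COc1ccc(OC)c(C(=O)CC(=O)c2c(O)cccc2O)c1 | intermediate
4 | 5-hydroxy-2-(2,5-dimethoxyphenyl)-4H-chromen-4-one | COc1ccc(OC)c(-c2cc(=O)c3c(O)cccc3o2)c1 | intermediate
5 | potassium 5-hydroxy-2-(2,5-dimethoxyphenyl)-4-oxo-4H-chromen-8-yl sulfate | COc1ccc(OC)c(-c2cc(=O)c3c(O)ccc(OS(=O)(=O)[O-])c3o2)c1.[K+] | intermediate
6 | 5,8-dihydroxy-2-(2,5-dimethoxyphenyl)-4H-chromen-4-one | COc1ccc(OC)c(-c2cc(=O)c3c(O)ccc(O)c3o2)c1 | intermediate
7 | 2-(2,5-dimethoxyphenyl)chromene-4,5,8-trione | O=C1C=CC(=O)C2=C1C(=O)C=C(c1cc(OC)ccc1OC)O2 | intermediate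
8 | methanol | CO | starting material
9 | 5,8-dihydroxy-6-methoxy-2-(2,5-dimethoxyphenyl)-4H-chromen-4-one | COc1ccc(OC)c(-c2cc(=O)c3c(O)c(OC)cc(O)c3o2)c1 | intermediate
10 | 6-methoxy-2-(2,5-dimethoxyphenyl)chromene-4,5,8-trione | COC1=CC(=O)C2=C(C1=O)C(=O)C=C(c1cc(OC)ccc1OC)O2 | intermediate
11 | 5,6,8-trimethoxy-2-(2,5-dimethoxyphenyl)-4H-chromen-4-one | COc1ccc(OC)c(-c2cc(=O)c3c(OC)c(OC)cc(OC)c3o2)c1 | target

Total step count: 7
Longest linear sequence: 7 steps (from 1)

Steps most likely to fail

Step 5.
- **What may go wrong:** The C6/C7 selectivity may erode or invert if zinc settles in the C4=O/C5=O pocket. Material may also be lost through reversible methanol attack at C8a that opens the pyranone.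
- **Check:** The site of addition would have to be established at 10 by HMBC of the lone ring-A proton, which correlates to C8a in the 6-methoxy series and to C4a in the 7-methoxy series.
- **Fallback:** It sets out from 6, avoids the quinone and rejoins at 11.
  - One equivalent of Me2SO4 with K2CO3 in acetone under argon should alkylate only the non-chelated 8-OH and give 5-hydroxy-8-methoxy-2-(2,5-dimethoxyphenyl)-4H-chromen-4-one F1.
  - Phenol-selective iodination (BnMe3N·ICl2, CaCO3, CH2Cl2–MeOH) can only go to C6, the one free position ortho to the phenol and para to O1. It should give 5-hydroxy-6-iodo-8-methoxy-2-(2,5-dimethoxyphenyl)-4H-chromen-4-one F2.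
  - Forced methylation of the chelated OH gives 6-iodo-5,8-dimethoxy-2-(2,5-dimethoxyphenyl)-4H-chromen-4-one F3.
  - Ullmann-type methoxylation (NaOMe, CuBr, DMF–MeOH, 110 °C) installs the C6 methoxy and delivers 11.

Step 3.
- **What may go wrong:** The chelated, electron-poor phenolate may convert poorly with persulfate, and the quinol may be over-oxidised in alkali.
- **Fallback:** It sets out from 4, replaces oxygen transfer by nitrogen transfer and rejoins at 7.
  - Azo coupling with diazotised sulfanilic acid in aq. NaOH–pyridine at 0–5 °C, para to the phenolate, should give 4-{(E)-[5-hydroxy-2-(2,5-dimethoxyphenyl)-4-oxo-4H-chromen-8-yl]diazenyl}benzenesulfonic acid F4.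
  - Dithionite cleavage of the azo bond gives 8-amino-5-hydroxy-2-(2,5-dimethoxyphenyl)-4H-chromen-4-one F5.
  - Oxidation of this p-aminophenol with FeCl3 in cold dilute HCl under a CH2Cl2 layer passes through the quinone imine, which hydrolyses. Quinone 7 is extracted as it forms.

Step 7.
- **What may go wrong:** Air may re-oxidise the hydroquinone phenolates in base, and alkylation of the chelated 5-OH may be incomplete.
- **Fallback:** It sets out from 10, bypasses free 9 and rejoins at 11.
  - Reductive acetylation (Zn dust, Ac2O, NaOAc) should give the air-stable 6-methoxy-2-(2,5-dimethoxyphenyl)-4-oxo-4H-chromene-5,8-diyl diacetate F6.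
  - F6 is then deacetylated and methylated in one operation (Me2SO4, K2CO3, acetone–MeOH, reflux). Each phenolate is alkylated as it is released, and 11 results.

Further compounds
F1 | step 5 | 5-hydroxy-8-methoxy-2-(2,5-dimethoxyphenyl)-4H-chromen-4-one | COc1ccc(OC)c(-c2cc(=O)c3c(O)ccc(OC)c3o2)c1
F2 | step 5 | 5-hydroxy-6-iodo-8-methoxy-2-(2,5-dimethoxyphenyl)-4H-chromen-4-one | COc1ccc(OC)c(-c2cc(=O)c3c(O)c(I)cc(OC)c3o2)c1
F3 | step 5 | 6-iodo-5,8-dimethoxy-2-(2,5-dimethoxyphenyl)-4H-chromen-4-one | COc1ccc(OC)c(-c2cc(=O)c3c(OC)c(I)cc(OC)c3o2)c1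
F4 | step 3 | 4-{(E)-[5-hydroxy-2-(2,5-dimethoxyphenyl)-4-oxo-4H-chromen-8-yl]diazenyl}benzenesulfonic acid | COc1ccc(OC)c(-c2cc(=O)c3c(O)ccc(/N=N/c4ccc(S(=O)(=O)O)cc4)c3o2)c1
F5 | step 3 | 8-amino-5-hydroxy-2-(2,5-dimethoxyphenyl)-4H-chromen-4-one | COc1ccc(OC)c(-c2cc(=O)c3c(O)ccc(N)c3o2)c1
F6 | step 7 | 6-methoxy-2-(2,5-dimethoxyphenyl)-4-oxo-4H-chromene-5,8-diyl diacetate | COc1ccc(OC)c(-c2cc(=O)c3c(OC(C)=O)c(OC)cc(OC(C)=O)c3o2)c1
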